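The readings were computed with made-up constants; the scatter is artificial.

At 25.0 h, I read the electrophile's apparent constant in the south run as 1.46 times that of the south-east run, close to the charge ratio of 1.50, so I took the rate as first order in nucleophile.

| flask | electrophile | nucleophile | temperature | remark | time |
|---|---|---|---|---|---|
| south | 12 mM | 3 equiv | −20 °C | the very flask that is asked about, followed so far |  |
| south-east | 12 mM | 2 equiv | −20 °C | run made earlier |  |
| flask | 12 mM | 3.00 equiv | −20 °C |  | 8.0 d |

| run | time / h | target / % | electrophile / % |
|---|---|---|---|
| south | 25.0 | 29 | 62 |
| south | 72.0 | 39 | 31 |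
| south | 120 | 39 | 19 |
| south | 192 | 31 | 9 |
| south-east | 2.00 | 4 | 97 |
| south-east | 5.00 | 6 | 93 |
| south-east | 10.0 | 11 | 88 |
| south-east | 25.0 | 21 | 72 |

(each reading ± 1.5 percentage points)

- dawn: change nothing and wait 8.0 d more
- noon: at 8.0 d take out 90% of the acid set free then present, then wait 8.0 d
- winter: at 8.0 d raise the temperature by 25 K, then wait 8.0 d
- midnight: at 8.0 d add nucleophile, 100% of the amount charged, then wait 8.0 d

- what is added takes up no volume worth counting
- what was read earlier has a scatter of 1.5 percentage points, one standard deviation
- the earlier runs do not show what temperature does; that part of a forecast is a guess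

* target, in percent of the electrophile first charged, at 8.0 d
* which option adds most target ("none" when 2 percentage points or less is all one gets) (dawn / noon / winter / midnight / none)
* target present, in percent of the electrophile first charged, after noon
* target present, in percent of the electrophile first charged, after midnight

The bench rule for a nucleophile in excess is pseudo-first-order decay. The first south reading gave a constant of 0.0191 h⁻¹, which put the electrophile left at 8.0 d at 2.54% of its charge. But the south run's constant between its last two readings was 0.0104 h⁻¹, lower. I supposed that each target frees acid, which takes up a second nucleophile. The charge then covers the electrophile by a ratio of 1.50, not 3.00, and there the rule stops working. So I put each answer back in: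

free share at the end, f = 1 − 2(1 − a)/equiv; w = (1 + f)/2; a = exp(−k·w·t)

first round: a = 2.54%, f = 0.350, w = 0.675

second round: a = 8.39%, f = 0.389, w = 0.695

last: a = 7.81%

I called w the working share: the mean of the nucleophile's free fraction at the start and at the end. The reckoned 7.81% stood near the reading of 9%. Target I took from its reading, 31%. Over the last two readings target fell 8 percentage points while the electrophile fell 10 points, and the supply left was smaller than that fall, so I expected no gain from the cold options. The earlier runs do not show what temperature does, so for winter I made no reckoning of my own.

The forecast gave 31% now, 7% after noon, 2% after midnight and none as best, holding that “every option loses target”, winter included.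

The flask held 32.0% target at 8.0 d. The best option was winter, adding 40 points, while dawn changed target by −3.2 points, noon left 28.7% and midnight 29.1%.

    electrophile + nucleophile → acid set free + target (k = 1.60 × 10⁻⁴ M⁻¹ s⁻¹, Ea = 60.0 kJ mol⁻¹)
    nucleophile + acid set free ⇌ protonated nucleophile, settled at all times (K = 33000 M⁻¹, ΔH = −18.0 kJ mol⁻¹)
    electrophile + acid set free → side product (k = 0.0130 M⁻¹ s⁻¹, Ea = 55.0 kJ mol⁻¹)
    target ⇌ isomer of the product (K = 2.40, k = 4.00 × 10⁻⁶ s⁻¹, Ea = 96.0 kJ mol⁻¹, ΔH = −47.0 kJ mol⁻¹)
    (constants at −20 °C)

In the flask, electrophile stood at 9.28% against the 7.81% that my working share of 0.695 gave. The neighbour flask, with 1.80 equiv of nucleophile, took the same rounds with its constant scaled to 0.0115 h⁻¹. The first round gave a = 11.0% and w = 0.506, the second a = 32.8% and w = 0.627, and the last a = 25.1%. That neighbour flask held 26.1% electrophile and 25.4% target.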